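The flask cannot turn more of its X into Z than its G allows: each Z costs one G, so G, the limiting reagent, caps Z at 90.0% of the X charged.

| flask | X | G | L | remark | volume of the second phase over the first |
|---|---|---|---|---|---|
| ash | 0.42 M | 0.27 M | 24 mM | run made earlier |  |
| elm | 0.66 M | 0.27 M | 24 mM | run made earlier |  |
| cedar | 0.30 M | 0.27 M | 48 mM | run made earlier |  |
| flask | 0.30 M | 0.270 M | 24 mM |  | 0.25 |

| run | time / min | Z / % |
|---|---|---|
| ash | 2.00 | 18.4 |
| ash | 6.00 | 41.4 |
| ash | 10.0 | 51.7 |
| ash | 15.0 | 57.4 |
| ash | 25.0 | 61.1 |
| ash | 30.0 | 62.1 |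
| elm | 2.50 | 20.8 |
| elm | 4.00 | 29.8 |
| elm | 6.00 | 34.9 |
| elm | 10.0 | 38.2 |
| elm | 20.0 | 40.8 |
| elm | 30.0 | 40.6 |
| cedar | 2.50 | 40.3 |
| cedar | 8.00 | 68.8 |
| cedar | 15.0 | 78.3 |
| cedar | 20.0 | 81.8 |
| cedar | 30.0 | 84.6 |

(each reading ± 0.5 percentage points)

- in the second phase: G, E; everything else is in the first
- charges count per volume of the first phase; a concentration in a rate is the amount of a species over the volume of its own phase; every rate counts per litre of the first phase
- what may be going on: L + G <-> Q + E; X + Q -> Z + L; Q -> J
- the earlier runs hold the two phases in the same ratio of volumes as the flask asked about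
- no earlier run changes the charge of G; that part of a forecast is a guess

* factor on the rate of making Z when 20% of the X are converted if G is charged twice over
* factor on the rate when 20% of the X are converted if L is charged at 2.5 mM instead

*Does the catalyst cost G too?* Yes. On the proposed steps, each Q formed net costs one G, and it stands as Q until it gives Z or J, so the G spent equals cZ + cJ + cQ.

*How much J per Z?* Q makes J at a rate proportional to cQ and Z at a rate proportional to cQ·cX, so cQ cancels. Define β, the cX at which Q goes to J as often as it gives Z. Then cJ = β ln(charged cX / present cX), whatever the catalyst charge.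

*Where do you read β?* In cedar, which has converted the largest share of its X. Its gains shrink with a time constant near 8.19 min, so I extend its Z to 85.8%. Taking cG and cQ as nil at that extended end leaves cJ = 12.5 mM, and so β = 6.38 mM.

*That rests on an extrapolation. Is it firm?* No, it is a rough reading: the extension adds 1.2 percentage points to the last reading, whose scatter is 0.5 points.

*So what happens at 20% conversion?* cJ = 1.42 mM at either charge of L. That is 5.92% of the catalyst at 24 mM but 56.8% at 2.5 mM. If the surviving catalyst splits between L and Q alike in both cases, my ratio is 0.0477.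

*And doubled G?* No earlier run changes its charge, and β says nothing on it, so I give no figure.

The forecast, holding that “Rate scales about linearly with L”, gives 1.1 for dbl and 0.09 for ratio, higher than my ratio.

    L + G ⇌ Q + E (K = 3.30, k = 0.760 M⁻¹ s⁻¹)
    X + Q → Z + L (k = 0.0891 M⁻¹ s⁻¹)
    Q → J (k = 6.12 × 10⁻⁴ s⁻¹)

The simulation gives a ratio of 0.0446, against my 0.0477, and a dbl of 1.09. As charged, the flask reaches 20% conversion at 2.02 min, with Z forming at 0.0247 M min⁻¹. At 2.5 mM, the second case, β puts cJ at 1.42 mM at that conversion. Back in this flask, X stands at 14.4% after 300 min, so β puts cJ at 12.4 mM, which is 51.5% of the catalyst charged, and J stands at 55.4%.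

Readings and results are simulated with made-up constants; scatter was added.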